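**Assumptions.** The target has no stereocentre and no configurable double bond, so it is achiral and no enantiomer has to be selected. The only stereodescriptor in the route is the Z geometry of a transient silyl enol ether. 1,3,5-Tris(benzyloxy)benzene is taken as a catalogue chemical.

## Retrosynthetic overview

1. The target comes from neutral hydrogenolysis of three phloroglucinol O-benzyl groups, which the aryl acetate survives.
2. The resorcinol monoacetate ring comes from dehydrogenating the enol acetate of a 2-alkylcyclohexane-1,3-dione. A dione can be O-acetylated only once, so the single acetate is placed without a statistical step.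
3. The key C–C bond joins ring C2 to the chain CH2. Dione C2 is made electrophilic as its phenyliodonium ylide (an enolonium equivalent) and receives the primary alkyl group of a B-alkyl-9-BBN. Both carbons are normally nucleophilic.
4. The aryl ketone comes from Lewis-acid-free Friedel–Crafts acylation of phloroglucinol tribenzyl ether with undec-10-enoic acid, which supplies all eleven chain carbons.
5. No ring is built by cyclisation. The phloroglucinol ring is bought aromatic. The resorcinol ring is bought as cyclohexane-1,3-dione and aromatised in the penultimate step.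

## Route

Step 1
Reactants: 1 1,3,5-tris(benzyloxy)benzene; 2 undec-10-enoic acid; 3 trifluoroacetic anhydride
Product: 5 1-[2,4,6-tris(benzyloxy)phenyl]undec-10-en-1-one, via mixed anhydride 4 (not isolated)
Conditions: 2 (1.1 equiv), TFAA (1.5 equiv), CH2Cl2, 0 °C → rt, 3 h; aq NaHCO3
Reagents that add atoms: none
Why: Friedel–Crafts acylation through a carboxylic–trifluoroacetic mixed anhydride needs no Lewis acid on this triply activated symmetric arene, so the benzyl ethers and terminal alkene survive, and the new ketone deactivates the ring against a second acylation.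

Step 2
Reactants: 6 cyclohexane-1,3-dione
Product: 7 2-(phenyl-λ3-iodanylidene)cyclohexane-1,3-dione (phenyliodonium ylide, drawn as the zwitterion)
Conditions: PhI(OAc)2 (1.0 equiv), KOH (2 equiv), MeOH, 0 °C, 2 h; ice-water, CH2Cl2 extraction, Et2O trituration
Reagents that add atoms: (diacetoxyiodo)benzene CC(=O)OI(OC(C)=O)c1ccccc1
Why: In this standard iodonium-ylide formation the dione enolate displaces acetate at I(III) and a second deprotonation gives a stable solid in which the normally nucleophilic C2 carries a hypernucleofuge.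

Step 3
Reactants: 5 1-[2,4,6-tris(benzyloxy)phenyl]undec-10-en-1-one; 8 9-borabicyclo[3.3.1]nonane (9-BBN); 7 phenyliodonium ylide
Product: 11 2-{11-oxo-11-[2,4,6-tris(benzyloxy)phenyl]undecyl}cyclohexane-1,3-dione, via B-alkyl-9-BBN adduct 9 (not isolated), via O-boron enolate 10 (not isolated)
Conditions: (i) 9-BBN (0.98 equiv, 0.5 M THF), 0 °C → rt, 4 h; (ii) 7 (1.2 equiv) in CH2Cl2, 0 °C → rt, dark, 12 h; (iii) H2O/THF, rt, then chromatography
Reagents that add atoms: none
Why: Proposed new method: 9-BBN adds anti-Markovnikov to the terminal alkene much faster than it reduces the twisted, di-ortho-substituted aryl ketone, and ylide 7 then serves as the enolonium equivalent of the dione, its C2 binding the vacant boron orbital to give a borate whose primary alkyl group makes a 1,2-metallate shift onto C2 with loss of PhI, after which boron moves to oxygen (10) and water releases 11; the closest known reaction types are the Hooz alkylation of α-diazocarbonyl compounds, the Brown alkylation of α-halo enolates with B-alkyl-9-BBN reagents (selective transfer of the B-alkyl group) and alkyl transfer from trialkylboranes to monocarbonyl and bis(sulfonyl) iodonium ylides.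

Step 4
Reactants: 11 2-{11-oxo-11-[2,4,6-tris(benzyloxy)phenyl]undecyl}cyclohexane-1,3-dione
Product: 12 3-oxo-2-{11-oxo-11-[2,4,6-tris(benzyloxy)phenyl]undecyl}cyclohex-1-en-1-yl acetate
Conditions: AcCl (1.2 equiv), pyridine (1.5 equiv), CH2Cl2, 0 °C, 1 h
Reagents that add atoms: acetyl chloride CC(=O)Cl
Why: O-acylation of a vinylogous acid takes up exactly one acetyl group because C2 is fully substituted and only one enol oxygen exists, so the future resorcinol is desymmetrised here while the hindered aryl ketone stays untouched.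

Step 5
Reactants: 12 enol acetate; 13 trimethylsilyl trifluoromethanesulfonate
Product: 16 3-hydroxy-2-{11-oxo-11-[2,4,6-tris(benzyloxy)phenyl]undecyl}phenyl acetate, via bis-silyl dienol ether 14 (not isolated), via bis-silyl arene 15 (not isolated)
Conditions: (i) TMSOTf (2.5 equiv), Et3N (3 equiv), CH2Cl2, 0 °C, 1 h, pentane trituration and filtration, crude; (ii) DDQ (1.05 equiv), CH2Cl2, 0 °C, 30 min; (iii) 1 M HCl/THF, 0 °C, 15 min
Reagents that add atoms: none
Why: Soft enolisation converts the vinylogous anhydride into a 1-acetoxy-3-silyloxycyclohexa-1,3-diene (either direction of deprotonation gives a diene of the same oxidation level) that DDQ aromatises within minutes by hydride abstraction and proton loss, far faster than it attacks the acyclic silyl enol ether or the benzyl ethers, and dilute acid then removes both TMS groups but not the aryl acetate, while any chain enone from over-oxidation is reduced again in step 6.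

Step 6
Reactants: 16 3-hydroxy-2-{11-oxo-11-[2,4,6-tris(benzyloxy)phenyl]undecyl}phenyl acetate
Product: 17 3-hydroxy-2-[11-oxo-11-(2,4,6-trihydroxyphenyl)undecyl]phenyl acetate (target)
Conditions: H2 (1 atm), 10% Pd/C, EtOAc, rt, 5 h; filter through Celite, neutral work-up
Reagents that add atoms: none
Why: Catalytic hydrogenolysis of benzyl aryl ethers in a neutral, non-nucleophilic solvent (no alcohol, no base) leaves the aryl acetate in place, and the hydrogen-bonded 2,4,6-trihydroxyphenyl ketone, a vinylogous acid, is not reduced at 1 atm.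

## Compound list

1 | 1,3,5-tris(benzyloxy)benzene | c1ccccc1COc1cc(OCc2ccccc2)cc(OCc2ccccc2)c1 | starting material
2 | undec-10-enoic acid | C=CCCCCCCCCC(=O)O | starting material
3 | trifluoroacetic anhydride | O=C(OC(=O)C(F)(F)F)C(F)(F)F | starting material
4 | undec-10-enoyl trifluoroacetate (mixed anhydride) | C=CCCCCCCCCC(=O)OC(=O)C(F)(F)F | intermediate
5 | 1-[2,4,6-tris(benzyloxy)phenyl]undec-10-en-1-one | C=CCCCCCCCCC(=O)c1c(OCc2ccccc2)cc(OCc2ccccc2)cc1OCc1ccccc1 | intermediate
6 | cyclohexane-1,3-dione | O=C1CCCC(=O)C1 | starting material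
7 | 2-(phenyl-λ3-iodanylidene)cyclohexane-1,3-dione (3-oxo-2-(phenyliodonio)cyclohex-1-en-1-olate) | O=C1CCCC([O-])=C1[I+]c1ccccc1 | intermediate
8 | 9-borabicyclo[3.3.1]nonane (9-BBN) | [H]B1C2CCCC1CCC2 | starting material
9 | 11-(9-borabicyclo[3.3.1]nonan-9-yl)-1-[2,4,6-tris(benzyloxy)phenyl]undecan-1-one | O=C(CCCCCCCCCCB1C2CCCC1CCC2)c1c(OCc2ccccc2)cc(OCc2ccccc2)cc1OCc1ccccc1 | intermediate
10 | 3-[(9-borabicyclo[3.3.1]nonan-9-yl)oxy]-2-{11-oxo-11-[2,4,6-tris(benzyloxy)phenyl]undecyl}cyclohex-2-en-1-one | O=C1CCCC(OB2C3CCCC2CCC3)=C1CCCCCCCCCCC(=O)c1c(OCc2ccccc2)cc(OCc2ccccc2)cc1OCc1ccccc1 | intermediate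
11 | 2-{11-oxo-11-[2,4,6-tris(benzyloxy)phenyl]undecyl}cyclohexane-1,3-dione | O=C1CCCC(=O)C1CCCCCCCCCCC(=O)c1c(OCc2ccccc2)cc(OCc2ccccc2)cc1OCc1ccccc1 | intermediate
12 | 3-oxo-2-{11-oxo-11-[2,4,6-tris(benzyloxy)phenyl]undecyl}cyclohex-1-en-1-yl acetate | CC(=O)OC1=C(CCCCCCCCCCC(=O)c2c(OCc3ccccc3)cc(OCc3ccccc3)cc2OCc2ccccc2)C(=O)CCC1 | intermediate
13 | trimethylsilyl trifluoromethanesulfonate | C[Si](C)(C)OS(=O)(=O)C(F)(F)F | starting material
14 | 2-{(10Z)-11-[2,4,6-tris(benzyloxy)phenyl]-11-[(trimethylsilyl)oxy]undec-10-en-1-yl}-3-[(trimethylsilyl)oxy]cyclohexa-1,3-dien-1-yl acetate | CC(=O)OC1=C(CCCCCCCCC/C=C(\O[Si](C)(C)C)c2c(OCc3ccccc3)cc(OCc3ccccc3)cc2OCc2ccccc2)C(O[Si](C)(C)C)=CCC1 | intermediate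
15 | 2-{(10Z)-11-[2,4,6-tris(benzyloxy)phenyl]-11-[(trimethylsilyl)oxy]undec-10-en-1-yl}-3-[(trimethylsilyl)oxy]phenyl acetate | CC(=O)Oc1cccc(O[Si](C)(C)C)c1CCCCCCCCC/C=C(\O[Si](C)(C)C)c1c(OCc2ccccc2)cc(OCc2ccccc2)cc1OCc1ccccc1 | intermediate
16 | 3-hydroxy-2-{11-oxo-11-[2,4,6-tris(benzyloxy)phenyl]undecyl}phenyl acetate | CC(=O)Oc1cccc(O)c1CCCCCCCCCCC(=O)c1c(OCc2ccccc2)cc(OCc2ccccc2)cc1OCc1ccccc1 | intermediate
17 | 3-hydroxy-2-[11-oxo-11-(2,4,6-trihydroxyphenyl)undecyl]phenyl acetate | CC(=O)Oc1cccc(O)c1CCCCCCCCCCC(=O)c1c(O)cc(O)cc1O | target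

## Step count and risks

Total step count: 6.
Longest linear sequence: 5 (steps 1, 3, 4, 5, 6). Step 2 is a one-step branch.

**Most likely to fail, 1: step 3.** The ylide may bind boron only through oxygen, a ring B–C bond of 9-BBN may migrate, or the ylide may decompose.
The fallback keeps dione C2 as the electrophile but uses it as a vinyl iodide in a palladium cross-coupling. It sets out from 6, together with borane 9 made as in step 3(i), and comes back at 11.
- Compound 6 is heated with MeOH, HC(OMe)3 and catalytic TsOH to give 3-methoxycyclohex-2-en-1-one F1.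
- Iodination at C2 (I2, CAN, MeCN) gives 2-iodo-3-methoxycyclohex-2-en-1-one F2.
- B-alkyl Suzuki–Miyaura coupling with 9 [PdCl2(dppf), Ph3As, Cs2CO3, DMF/THF/H2O, rt] gives 3-methoxy-2-{11-oxo-11-[2,4,6-tris(benzyloxy)phenyl]undecyl}cyclohex-2-en-1-one F3.
- 1 M HCl in THF hydrolyses the vinylogous ester to 11.

**Most likely to fail, 2: step 5.** The labile vinylogous-anhydride acetate may be lost under TMSOTf/amine, or the oxidation may be incomplete.
The fallback desymmetrises with a robust benzyl vinylogous ester, aromatises catalytically and acetylates afterwards. It sets out from 11 and comes back at 17.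
- Compound 11 with BnOH and catalytic TsOH (toluene, Dean–Stark) gives 3-(benzyloxy)-2-{11-oxo-11-[2,4,6-tris(benzyloxy)phenyl]undecyl}cyclohex-2-en-1-one F4.
- Pd(II)-catalysed aerobic dehydrogenation [Pd(TFA)2, 2-(dimethylamino)pyridine, TsOH, O2, DMSO, 80 °C] gives 3-(benzyloxy)-2-{11-oxo-11-[2,4,6-tris(benzyloxy)phenyl]undecyl}phenol F5.
- Ac2O/pyridine gives 3-(benzyloxy)-2-{11-oxo-11-[2,4,6-tris(benzyloxy)phenyl]undecyl}phenyl acetate F6.
- The conditions of step 6 remove all four benzyl groups to give 17.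

**Most likely to fail, 3: step 1.** The liberated TFA may cause benzyl cleavage or migration, or the acylation may be sluggish.
The fallback reverses the roles, adding an aryl anion to a Weinreb amide. It sets out from 1 and 2 and comes back at 5.
- Compound 1 with NBS (CH2Cl2, 0 °C) gives 2-bromo-1,3,5-tris(benzyloxy)benzene F7.
- Compound 2 with CDI and then MeNHOMe·HCl gives N-methoxy-N-methylundec-10-enamide F8.
- Bromine–lithium exchange on F7 (n-BuLi, THF, −78 °C) gives [2,4,6-tris(benzyloxy)phenyl]lithium F9.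
- F9 adds to F8, and an NH4Cl quench gives 5.

## Further compounds

F1 | step 3 | 3-methoxycyclohex-2-en-1-one | COC1=CC(=O)CCC1
F2 | step 3 | 2-iodo-3-methoxycyclohex-2-en-1-one | COC1=C(I)C(=O)CCC1
F3 | step 3 | 3-methoxy-2-{11-oxo-11-[2,4,6-tris(benzyloxy)phenyl]undecyl}cyclohex-2-en-1-one | COC1=C(CCCCCCCCCCC(=O)c2c(OCc3ccccc3)cc(OCc3ccccc3)cc2OCc2ccccc2)C(=O)CCC1
F4 | step 5 | 3-(benzyloxy)-2-{11-oxo-11-[2,4,6-tris(benzyloxy)phenyl]undecyl}cyclohex-2-en-1-one | O=C1CCCC(OCc2ccccc2)=C1CCCCCCCCCCC(=O)c1c(OCc2ccccc2)cc(OCc2ccccc2)cc1OCc1ccccc1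
F5 | step 5 | 3-(benzyloxy)-2-{11-oxo-11-[2,4,6-tris(benzyloxy)phenyl]undecyl}phenol | Oc1cccc(OCc2ccccc2)c1CCCCCCCCCCC(=O)c1c(OCc2ccccc2)cc(OCc2ccccc2)cc1OCc1ccccc1
F6 | step 5 | 3-(benzyloxy)-2-{11-oxo-11-[2,4,6-tris(benzyloxy)phenyl]undecyl}phenyl acetate | CC(=O)Oc1cccc(OCc2ccccc2)c1CCCCCCCCCCC(=O)c1c(OCc2ccccc2)cc(OCc2ccccc2)cc1OCc1ccccc1
F7 | step 1 | 2-bromo-1,3,5-tris(benzyloxy)benzene | Brc1c(OCc2ccccc2)cc(OCc2ccccc2)cc1OCc1ccccc1
F8 | step 1 | N-methoxy-N-methylundec-10-enamide | C=CCCCCCCCCC(=O)N(C)OC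
F9 | step 1 | [2,4,6-tris(benzyloxy)phenyl]lithium | [Li]c1c(OCc2ccccc2)cc(OCc2ccccc2)cc1OCc1ccccc1
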